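**Plan**
- Retrosynthesis: cut the six benzyl ethers, then the ester C–O bond at C3, then return C3 to a ketone (flavan-3-one) and mask it as its enol benzoate, a 4H-chromene.
- Ring C of that 4H-chromene is cut at C4–C4a and O1–C8a, giving a ring A aryne and a ring B 1-aroylvinyl benzoate.
- Enabling feature: at the enone oxidation level O1–C2–C3–C4 is a 1-oxabuta-1,3-diene. C4a/C8a of ring A, with oxygen on C5 and C7, are the two carbons of a 3,5-dialkoxybenzyne polarised so that O adds at C8a and C4 at C4a.
- Forward: the ring B oxadiene (4 steps) and the ring A silyl triflate (2 steps) are joined in an aryne oxa-[4+2] that closes ring C. Enol ester cleavage, reduction, acylation and debenzylation follow.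
- Stereochemistry: C2 and C3 are both set in one Ru-catalysed hydrogenation of the racemic flavan-3-one under dynamic kinetic resolution (C2 equilibrates, hydride enters anti to the C2 aryl group, giving 2,3-cis, 2R,3R).

Key step: step 7

Assumption: compounds 1, 6 and 15 are taken as commercial. The hand of the hydrogenation catalyst in step 9 is assigned by analogy with 2-substituted cycloalkanones; the mirror-image complex is used if the sense of induction is found to be opposite.

**Step 1**
Reactants: 1 3,4,5-tris(benzyloxy)benzaldehyde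
Product: 2 1-[3,4,5-tris(benzyloxy)phenyl]propan-1-ol (racemic)
Conditions: EtMgBr, THF, 0 °C; aq. NH4Cl
Reagents that add atoms: ethylmagnesium bromide, CC[Mg]Br
Why: Grignard addition to an aryl aldehyde; the carbinol centre forms racemic and is removed in step 2.

**Step 2**
Reactants: 2 1-[3,4,5-tris(benzyloxy)phenyl]propan-1-ol
Product: 3 1-[3,4,5-tris(benzyloxy)phenyl]propan-1-one
Conditions: (n-Pr4N)RuO4 (cat.), N-methylmorpholine N-oxide, 4 Å MS, CH2Cl2, rt
Reagents that add atoms: none
Why: Ley–Griffith oxidation of a secondary benzylic alcohol under neutral conditions that leave benzyl ethers untouched.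

**Step 3**
Reactants: 3 1-[3,4,5-tris(benzyloxy)phenyl]propan-1-one
Product: 4 1-[3,4,5-tris(benzyloxy)phenyl]propane-1,2-dione
Conditions: SeO2, 1,4-dioxane/H2O, reflux
Reagents that add atoms: selenium dioxide, O=[Se]=O
Why: Riley oxidation converts the only enolisable methylene next to the aryl ketone into a carbonyl group.

**Step 4**
Reactants: 4 1-[3,4,5-tris(benzyloxy)phenyl]propane-1,2-dione
Product: 5 3-oxo-3-[3,4,5-tris(benzyloxy)phenyl]prop-1-en-2-yl benzoate
Conditions: PhCOCl, Et3N, THF/DMPU, −20 °C to rt
Reagents that add atoms: benzoyl chloride, O=C(Cl)c1ccccc1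
Why: O-acylation of the amine-generated enolate of a 1,2-dione, as used to make 1-acetylvinyl arenecarboxylates from butane-2,3-dione; only the methyl group can enolise, so a single enol benzoate should form.

**Step 5**
Reactants: 6 3,5-bis(benzyloxy)phenol
Product: 7 3,5-bis(benzyloxy)-2-bromophenol
Conditions: N-bromosuccinimide (1.0 equiv), i-Pr2NH (cat.), CH2Cl2, −78 °C
Reagents that add atoms: N-bromosuccinimide, O=C1CCC(=O)N1Br
Why: Electrophilic aromatic bromination, with amine-mediated delivery at low temperature favouring the position ortho to the hydroxyl group and one equivalent limiting dibromination.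

**Step 6**
Reactants: 7 3,5-bis(benzyloxy)-2-bromophenol
Product: 10 3,5-bis(benzyloxy)-2-(trimethylsilyl)phenyl trifluoromethanesulfonate, via trimethylsilyl ether 8 (not isolated), via lithium 2-silylphenolate 9 (not isolated)
Conditions: (Me3Si)2NH, THF, 70 °C, evaporate; n-BuLi, THF, −78 °C; Tf2O, −78 °C to rt
Reagents that add atoms: hexamethyldisilazane, C[Si](C)(C)N[Si](C)(C)C; trifluoromethanesulfonic anhydride, O=S(=O)(OS(=O)(=O)C(F)(F)F)C(F)(F)F
Why: O-silylation, bromine–lithium exchange with 1,3 oxygen-to-carbon silyl shift (retro-Brook rearrangement) and triflation of the phenolate is the standard route to ortho-silylaryl triflates, and the fast exchange at −78 °C spares the benzyl ethers.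

**Step 7**
Reactants: 5 3-oxo-3-[3,4,5-tris(benzyloxy)phenyl]prop-1-en-2-yl benzoate; 10 3,5-bis(benzyloxy)-2-(trimethylsilyl)phenyl trifluoromethanesulfonate
Product: 12 5,7-bis(benzyloxy)-2-[3,4,5-tris(benzyloxy)phenyl]-4H-chromen-3-yl benzoate, via 3,5-bis(benzyloxy)benzyne 11 (not isolated)
Conditions: CsF (3 equiv), MeCN/toluene, rt, slow addition of 10 (1.3 equiv), argon
Reagents that add atoms: none
Why: Proposed new method: fluoride-induced 1,2-elimination of 10 gives aryne 11, which is trapped by the s-cis enone 5 acting as a 1-oxabuta-1,3-diene in a polar, strongly asynchronous [4+2] cycloaddition in which the ketone oxygen bonds first and the aryl carbanion character developing next to the benzyloxy group then closes on the terminal CH2. The closest known reaction types are the hetero-Diels–Alder reactions of arynes with 1-azadienes and with ortho-quinone methides, the aryne plus enal route to 2H-chromenes, and the heterodiene behaviour of 1-acylvinyl carboxylates. Ring C closes in the [4+2] mode as a six-membered ring (in the stepwise reading a 6-endo-trig attack of the aryl anion on the enone beta carbon), and no stereocentre is created because C2 and C3 emerge as an enol ester double bond. Three selectivities are needed: the orientation on the unsymmetrical aryne, six-membered closure instead of [2+2] closure at the carbonyl carbon, and oxygen-first instead of carbon-first bonding. The first is secured by the inductive effect of the benzyloxy group flanking the aryne, which sends the nucleophilic oxygen to the remote aryne carbon (future C8a) and leaves the carbon next to it (future C4a) for C4, and the second by the fully substituted, conjugated ketone carbon set against an unhindered terminal methylene that offers no allylic hydrogen for an ene reaction. The third rests on the benzoyloxy group, which damps the enol-type nucleophilicity of the CH2 terminus, and on the para-benzyloxy group of the aroyl ring, which raises the donor strength of the carbonyl oxygen.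

**Step 8**
Reactants: 12 5,7-bis(benzyloxy)-2-[3,4,5-tris(benzyloxy)phenyl]-4H-chromen-3-yl benzoate
Product: 13 5,7-bis(benzyloxy)-2-[3,4,5-tris(benzyloxy)phenyl]chroman-3-one (racemic)
Conditions: K2CO3 (0.2 equiv), degassed MeOH/THF, 0 °C; AcOH quench; used crude
Reagents that add atoms: none
Why: Methanolysis of the activated enol benzoate releases the enol, which tautomerises to the ketone; C2 forms racemic and stays configurationally labile, which step 9 exploits.

**Step 9**
Reactants: 13 5,7-bis(benzyloxy)-2-[3,4,5-tris(benzyloxy)phenyl]chroman-3-one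
Product: 14 (2R,3R)-5,7-bis(benzyloxy)-2-[3,4,5-tris(benzyloxy)phenyl]chroman-3-ol
Conditions: H2 (8 atm), trans-RuCl2[(S)-xylbinap][(S)-daipen] (1 mol %), t-BuOK (10 mol %), i-PrOH/THF, rt
Reagents that add atoms: none
Why: Noyori-type asymmetric ketone hydrogenation with dynamic kinetic resolution: C2 (alpha to the carbonyl, benzylic and oxygen-bearing) should racemise quickly through the enolate under the basic conditions, while the chiral ruthenium hydride reduces one ketone enantiomer with hydride delivery anti to the C2 aryl group, setting C3 cis to C2 and both centres as 2R,3R.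

**Step 10**
Reactants: 14 (2R,3R)-5,7-bis(benzyloxy)-2-[3,4,5-tris(benzyloxy)phenyl]chroman-3-ol; 15 4-(benzyloxy)benzoyl chloride
Product: 16 (2R,3R)-5,7-bis(benzyloxy)-2-[3,4,5-tris(benzyloxy)phenyl]chroman-3-yl 4-(benzyloxy)benzoate
Conditions: pyridine, DMAP (cat.), CH2Cl2, 0 °C to rt
Reagents that add atoms: none
Why: DMAP-catalysed acylation of the secondary alcohol by an aroyl chloride; the C3–O bond is not broken, so the configuration is retained.

**Step 11**
Reactants: 16 (2R,3R)-5,7-bis(benzyloxy)-2-[3,4,5-tris(benzyloxy)phenyl]chroman-3-yl 4-(benzyloxy)benzoate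
Product: 17 epigallocatechin 3-O-(4-hydroxybenzoate)
Conditions: H2 (1 atm), Pd(OH)2 on carbon, THF/MeOH, rt, then filtration under argon
Reagents that add atoms: none
Why: Hydrogenolysis of the six benzyl ethers under neutral conditions, as practised on benzylated catechin esters, should leave the ester and the ring C–O bonds intact and touches no stereocentre.

**Compound list**
1 | 3,4,5-tris(benzyloxy)benzaldehyde | O=Cc1cc(OCc2ccccc2)c(OCc2ccccc2)c(OCc2ccccc2)c1 | starting material
2 | 1-[3,4,5-tris(benzyloxy)phenyl]propan-1-ol (racemic) | CCC(O)c1cc(OCc2ccccc2)c(OCc2ccccc2)c(OCc2ccccc2)c1 | intermediate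
3 | 1-[3,4,5-tris(benzyloxy)phenyl]propan-1-one | CCC(=O)c1cc(OCc2ccccc2)c(OCc2ccccc2)c(OCc2ccccc2)c1 | intermediate
4 | 1-[3,4,5-tris(benzyloxy)phenyl]propane-1,2-dione | CC(=O)C(=O)c1cc(OCc2ccccc2)c(OCc2ccccc2)c(OCc2ccccc2)c1 | intermediate
5 | 3-oxo-3-[3,4,5-tris(benzyloxy)phenyl]prop-1-en-2-yl benzoate | C=C(OC(=O)c1ccccc1)C(=O)c1cc(OCc2ccccc2)c(OCc2ccccc2)c(OCc2ccccc2)c1 | intermediate
6 | 3,5-bis(benzyloxy)phenol | Oc1cc(OCc2ccccc2)cc(OCc2ccccc2)c1 | starting material
7 | 3,5-bis(benzyloxy)-2-bromophenol | Oc1cc(OCc2ccccc2)cc(OCc2ccccc2)c1Br | intermediate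
8 | [3,5-bis(benzyloxy)-2-bromophenoxy]trimethylsilane | C[Si](C)(C)Oc1cc(OCc2ccccc2)cc(OCc2ccccc2)c1Br | intermediate
9 | lithium 3,5-bis(benzyloxy)-2-(trimethylsilyl)phenolate | [Li+].[O-]c1cc(OCc2ccccc2)cc(OCc2ccccc2)c1[Si](C)(C)C | intermediate
10 | 3,5-bis(benzyloxy)-2-(trimethylsilyl)phenyl trifluoromethanesulfonate | C[Si](C)(C)c1c(OS(=O)(=O)C(F)(F)F)cc(OCc2ccccc2)cc1OCc1ccccc1 | intermediate
11 | 3,5-bis(benzyloxy)benzyne | C1#CC(OCc2ccccc2)=CC(OCc2ccccc2)=C1 | intermediate
12 | 5,7-bis(benzyloxy)-2-[3,4,5-tris(benzyloxy)phenyl]-4H-chromen-3-yl benzoate | O=C(OC1=C(c2cc(OCc3ccccc3)c(OCc3ccccc3)c(OCc3ccccc3)c2)Oc2cc(OCc3ccccc3)cc(OCc3ccccc3)c2C1)c1ccccc1 | intermediate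
13 | 5,7-bis(benzyloxy)-2-[3,4,5-tris(benzyloxy)phenyl]chroman-3-one (racemic) | O=C1Cc2c(OCc3ccccc3)cc(OCc3ccccc3)cc2OC1c1cc(OCc2ccccc2)c(OCc2ccccc2)c(OCc2ccccc2)c1 | intermediate
14 | (2R,3R)-5,7-bis(benzyloxy)-2-[3,4,5-tris(benzyloxy)phenyl]chroman-3-ol | O[C@@H]1Cc2c(OCc3ccccc3)cc(OCc3ccccc3)cc2O[C@@H]1c1cc(OCc2ccccc2)c(OCc2ccccc2)c(OCc2ccccc2)c1 | intermediate
15 | 4-(benzyloxy)benzoyl chloride | O=C(Cl)c1ccc(OCc2ccccc2)cc1 | starting material
16 | (2R,3R)-5,7-bis(benzyloxy)-2-[3,4,5-tris(benzyloxy)phenyl]chroman-3-yl 4-(benzyloxy)benzoate | O=C(O[C@@H]1Cc2c(OCc3ccccc3)cc(OCc3ccccc3)cc2O[C@@H]1c1cc(OCc2ccccc2)c(OCc2ccccc2)c(OCc2ccccc2)c1)c1ccc(OCc2ccccc2)cc1 | intermediate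
17 | epigallocatechin 3-O-(4-hydroxybenzoate), (2R,3R) | O=C(O[C@@H]1Cc2c(O)cc(O)cc2O[C@@H]1c1cc(O)c(O)c(O)c1)c1ccc(O)cc1 | target

**Step count and risks**
Total steps: 11. Longest linear sequence: 9 (steps 1, 2, 3, 4, 7, 8, 9, 10, 11); steps 5 and 6 form the ring A arm.

Steps most likely to fail:

1. Step 7 (Proposed new method). Possible failure processes:
   - closure of the aryl anion at the carbonyl carbon ([2+2]), followed by ring opening and electrocyclisation to the isomeric 4-aryl-2H-chromene skeleton;
   - [2+2] addition of the aryne across the enol ester double bond;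
   - ene reaction of the C4 hydrogens of the product with excess aryne;
   - fluoride-induced cleavage of the enol ester.

   Fallback, from 5 and 6, returning at 12: Lewis-acid-catalysed Friedel–Crafts conjugate addition of phenol 6 (Sc(OTf)3 cat., CH2Cl2) to enone 5 should alkylate the ring position ortho to the hydroxyl group and give 3-[2,4-bis(benzyloxy)-6-hydroxyphenyl]-1-oxo-1-[3,4,5-tris(benzyloxy)phenyl]propan-2-yl benzoate F1. Acid-catalysed hemiketalisation and dehydration (p-TsOH cat., toluene, water removal) then closes ring C through O1–C2 and gives 12. Both are known reaction types for phenols and enones.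

2. Step 9. Possible failure processes: racemisation of C2 too slow relative to reduction, poor face discrimination for a ketone flanked by two sp3 carbons, or erosion of the cis preference.

   Fallback, from 13, returning at 14: reduction with LiBH(s-Bu)3 in THF at −78 °C (hydride anti to the C2 aryl group, a known outcome for this ketone class) should give racemic cis-5,7-bis(benzyloxy)-2-[3,4,5-tris(benzyloxy)phenyl]chroman-3-ol F2. Esterification with (2S)-2-methoxy-2-phenylacetic acid (DCC, DMAP) and separation of the diastereomers gives (2R,3R)-5,7-bis(benzyloxy)-2-[3,4,5-tris(benzyloxy)phenyl]chroman-3-yl (2S)-2-methoxy-2-phenylacetate F3. Saponification (LiOH, THF/MeOH/H2O) returns 14.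

3. Step 5. Possible failure processes: bromination at the position between the two benzyloxy groups (para to the hydroxyl group) or double bromination.

   Fallback, from 6, returning at 10 (steps 5 and 6 are bypassed): carbamoylation with isopropyl isocyanate and Et3N gives 3,5-bis(benzyloxy)phenyl N-(propan-2-yl)carbamate F4. In situ N-silylation (TBSOTf, TMEDA), carbamate-directed ortho-lithiation (n-BuLi, TMEDA, −78 °C) and quench with Me3SiCl give 3,5-bis(benzyloxy)-2-(trimethylsilyl)phenyl N-(propan-2-yl)carbamate F5. Carbamate cleavage with DBU and Et2NH in MeCN, followed by PhNTf2, gives 10.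

**Further compounds**
F1 | step 7 | 3-[2,4-bis(benzyloxy)-6-hydroxyphenyl]-1-oxo-1-[3,4,5-tris(benzyloxy)phenyl]propan-2-yl benzoate (racemic) | O=C(OC(Cc1c(O)cc(OCc2ccccc2)cc1OCc1ccccc1)C(=O)c1cc(OCc2ccccc2)c(OCc2ccccc2)c(OCc2ccccc2)c1)c1ccccc1
F2 | step 9 | cis-5,7-bis(benzyloxy)-2-[3,4,5-tris(benzyloxy)phenyl]chroman-3-ol (racemate, both enantiomers written) | O[C@@H]1Cc2c(OCc3ccccc3)cc(OCc3ccccc3)cc2O[C@@H]1c1cc(OCc2ccccc2)c(OCc2ccccc2)c(OCc2ccccc2)c1.O[C@H]1Cc2c(OCc3ccccc3)cc(OCc3ccccc3)cc2O[C@H]1c1cc(OCc2ccccc2)c(OCc2ccccc2)c(OCc2ccccc2)c1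
F3 | step 9 | (2R,3R)-5,7-bis(benzyloxy)-2-[3,4,5-tris(benzyloxy)phenyl]chroman-3-yl (2S)-2-methoxy-2-phenylacetate | CO[C@H](C(=O)O[C@@H]1Cc2c(OCc3ccccc3)cc(OCc3ccccc3)cc2O[C@@H]1c1cc(OCc2ccccc2)c(OCc2ccccc2)c(OCc2ccccc2)c1)c1ccccc1
F4 | step 5 | 3,5-bis(benzyloxy)phenyl N-(propan-2-yl)carbamate | CC(C)NC(=O)Oc1cc(OCc2ccccc2)cc(OCc2ccccc2)c1
F5 | step 5 | 3,5-bis(benzyloxy)-2-(trimethylsilyl)phenyl N-(propan-2-yl)carbamate | CC(C)NC(=O)Oc1cc(OCc2ccccc2)cc(OCc2ccccc2)c1[Si](C)(C)C
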